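**Retrosynthetic overview**
1. Target 4 ⇒ 3,5,7,2',4'-pentamethoxyflavone 2 by disconnecting the C5'–O bond. The phenol oxygen is installed last, by C–H borylation/oxidation at the only aryl C–H that has a single small ortho neighbour.
2. 2 ⇒ morin 1 by disconnecting five O–CH3 bonds. Morin is a commercial flavonol that already carries the C15 skeleton and the 3,5,7,2',4' oxygen pattern.
3. No ring is formed in the route: the chromone (A/C) and B rings are bought in with 1. Every bond made is C–O; the C–B bond is transient.

Assumption: the target has no stereocentre, so there is no enantiomer to control; commercial morin hydrate (dried at 110 °C under vacuum) is taken as a cheap starting material.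

**Step 1**
Reactants: 1 morin (2-(2,4-dihydroxyphenyl)-3,5,7-trihydroxy-4H-chromen-4-one)
Product: 2 3,5,7,2',4'-pentamethoxyflavone (2-(2,4-dimethoxyphenyl)-3,5,7-trimethoxy-4H-chromen-4-one)
Conditions: Me2SO4 (8 equiv), K2CO3 (10 equiv), dry acetone, reflux, N2, 36 h; aq. NH3 quench
Reagents that add atoms: dimethyl sulfate, COS(=O)(=O)OC
Why: Exhaustive Williamson O-methylation of the five phenolic/enolic OH groups, where excess reagent and long reflux also methylate the chelated 5-OH and the inert atmosphere prevents base/air degradation of the flavonol; no stereocentre is formed.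

**Step 2**
Reactants: 2 3,5,7,2',4'-pentamethoxyflavone
Product: 4 5'-hydroxy-3,5,7,2',4'-pentamethoxyflavone, via 5'-Bpin boronate 3 (not isolated)
Conditions: [Ir(OMe)(cod)]2 (3 mol %), 3,4,7,8-Me4-phen (6 mol %), B2pin2 (1.5 equiv), THF, 80 °C (sealed), 24 h; evaporate volatiles; then NaBO3·4H2O (3 equiv), THF/H2O 1:1, rt, 2 h; aq. NH4Cl/Na2S2O3 work-up
Reagents that add atoms: bis(pinacolato)diboron, CC1(C)OB(OC1(C)C)B1OC(C)(C)C(C)(C)O1 (gives the Bpin group of intermediate 3 only); sodium perborate, [Na+].[O-]B1OO1 (gives the oxygen of the 5'-OH)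
Why: Proposed new method: the Ir(III) tris(boryl) catalyst activates aryl C–H bonds under steric control and should pick C5'–H, because it is the only one of the five aryl C–H bonds with a single small ortho neighbour (the 4'-OMe, whose methyl can turn away and which acidifies that C–H), while C6 and C3' lie between two OMe groups, C8 lies between OMe and the ring oxygen and C6' sits beside the twisted chromenyl group, and the C–B bond is then converted at the same carbon into the C5'–O bond by peroxide addition to boron and 1,2-aryl shift; the closest known reaction type is the one-pot Ir/bipyridine arene C–H borylation–oxidation that makes phenols from simple arenes, which has not been shown on a polymethoxylated flavone or with a methoxy-flanked C–H as the intended site.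

**Compound list**
1 | morin, 2-(2,4-dihydroxyphenyl)-3,5,7-trihydroxy-4H-chromen-4-one | Oc1cc(O)c2c(=O)c(O)c(-c3ccc(O)cc3O)oc2c1 | starting material
2 | 3,5,7,2',4'-pentamethoxyflavone, 2-(2,4-dimethoxyphenyl)-3,5,7-trimethoxy-4H-chromen-4-one | COc1cc(OC)c2c(=O)c(OC)c(-c3ccc(OC)cc3OC)oc2c1 | intermediate
3 | 5'-Bpin boronate, 2-[2,4-dimethoxy-5-(4,4,5,5-tetramethyl-1,3,2-dioxaborolan-2-yl)phenyl]-3,5,7-trimethoxy-4H-chromen-4-one (formed in the flask, not isolated) | COc1cc(OC)c2c(=O)c(OC)c(-c3cc(B4OC(C)(C)C(C)(C)O4)c(OC)cc3OC)oc2c1 | intermediate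
4 | 5'-hydroxy-3,5,7,2',4'-pentamethoxyflavone, 2-(5-hydroxy-2,4-dimethoxyphenyl)-3,5,7-trimethoxy-4H-chromen-4-one | COc1cc(OC)c2c(=O)c(OC)c(-c3cc(O)c(OC)cc3OC)oc2c1 | target

**Total step count:** 2. **Longest linear sequence:** 2.

**Steps most likely to fail.** The route has only two steps, so both are ranked and the two stages of step 2 are ranked separately.

1. Step 2, C–H borylation stage (the proposed new step). The risks are low conversion at a methoxy-flanked C–H, or borylation at C8 or C6'. The fallback uses known chemistry only; it sets out from compound 2 and comes back to the route at compound 4. Pentamethoxyflavone 2 is cleaved with KOH in aqueous ethanol at reflux, the classical alkaline fission of a 3-methoxyflavone. This gives 1-(2-hydroxy-4,6-dimethoxyphenyl)-2-methoxyethan-1-one F1, which keeps the A ring and the future C3–OMe. Claisen–Schmidt condensation of this ketone with purchased 5-bromo-2,4-dimethoxybenzaldehyde (KOH, EtOH, rt) gives (Z)-3-(5-bromo-2,4-dimethoxyphenyl)-1-(2-hydroxy-4,6-dimethoxyphenyl)-2-methoxyprop-2-en-1-one F2. Dehydrogenative oxa-cyclisation (SeO2, isoamyl alcohol, reflux, the classical method for 2'-hydroxy-α-methoxychalcones) closes the pyranone ring to 5'-bromo-3,5,7,2',4'-pentamethoxyflavone F3. Pd-catalysed C–O coupling (tBuBrettPhos Pd G3, benzaldoxime as hydroxide surrogate, Cs2CO3, DMF, 80 °C) then converts C–Br into C–OH and gives 4.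

2. Step 2, oxidation stage. The risks are protodeboronation of the electron-rich ortho-methoxy boronate, or over-oxidation of the resulting p-methoxyphenol. The fallback sets out from compound 3, which is then isolated by chromatography, and comes back at compound 4. Cu(II)-mediated bromodeboronation (CuBr2, MeOH/H2O, 80 °C) replaces boron by bromine to give 5'-bromo-3,5,7,2',4'-pentamethoxyflavone F3, and the Pd-catalysed hydroxylation described above gives 4 without any peroxide.

3. Step 1. The risks are incomplete methylation of the hydrogen-bonded 5-OH, some C-methylation, and base/air degradation of the flavonol. The fallback sets out from compound 1 and comes back at compound 2. The single exhaustive alkylation is replaced by a staged one. Morin 1 is methylated only at its four acidic hydroxyls (MeI 4.5 equiv, K2CO3, acetone, 45 °C, N2) to 5-hydroxy-3,7,2',4'-tetramethoxyflavone F4, which is purified by crystallisation. Its chelated 5-OH is then alkylated separately as the sodium phenoxide (NaH, MeI, DMF, 0 °C to rt) to give 2.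

**Further compounds**
F1 | step 2 | 1-(2-hydroxy-4,6-dimethoxyphenyl)-2-methoxyethan-1-one | COCC(=O)c1c(O)cc(OC)cc1OC
F2 | step 2 | (Z)-3-(5-bromo-2,4-dimethoxyphenyl)-1-(2-hydroxy-4,6-dimethoxyphenyl)-2-methoxyprop-2-en-1-one | COc1cc(O)c(C(=O)/C(OC)=C/c2cc(Br)c(OC)cc2OC)c(OC)c1
F3 | step 2 | 5'-bromo-3,5,7,2',4'-pentamethoxyflavone, 2-(5-bromo-2,4-dimethoxyphenyl)-3,5,7-trimethoxy-4H-chromen-4-one | COc1cc(OC)c2c(=O)c(OC)c(-c3cc(Br)c(OC)cc3OC)oc2c1
F4 | step 1 | 5-hydroxy-3,7,2',4'-tetramethoxyflavone, 2-(2,4-dimethoxyphenyl)-5-hydroxy-3,7-dimethoxy-4H-chromen-4-one | COc1cc(O)c2c(=O)c(OC)c(-c3ccc(OC)cc3OC)oc2c1
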